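## Analysis of the target

Target 29 is a linear hexamer of benzene rings joined by five diaryl ether oxygens. It carries sixteen free phenolic hydroxyls and no carbon substituent. With the rings lettered A to F from the 2,4,6-trihydroxyphenoxy end, ring A is a 2,4,6-trihydroxyphenyl group and ring F a 3,4,5-trihydroxyphenyl group. Rings B and D are identical pentaoxygenated rings (ether oxygens at C1 and C6, hydroxyls at C3, C4 and C5, the only hydrogen at C2), and rings C and E are identical 3,5-dihydroxy-1,4-phenylenedioxy rings. There is no stereocentre and no isolable axis, so nothing stereochemical has to be set; the only repeat to exploit is that the B–O–C pair recurs unchanged as the D–O–E pair. The free polyphenol is the sensitive part: the pyrogallol-type arrays on rings B, D and F autoxidise quickly, above all in base, so the hydroxyls stay masked until the last step, while the diaryl ether bonds tolerate acid, base, hydrogenolysis and Lewis acids. The first difficulty is that every ether bond joins two electron-rich rings and is flanked by two or three ortho oxygen substituents (three at the A–B and C–D links), the worst case for diaryl ether coupling. The second is that rings B and D need two ether positions told apart from three hydroxyl positions within five contiguous oxygens. The strategy rests on ring B: C1, C6, C5 and C4 with their oxygens correspond to the four carbons of a squaric acid derivative, and C3 with its oxygen plus C2–H to a 1-alkoxyvinyl unit, so the ring can be closed between C1 and C2 with all five oxygens in place and already differentiated.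

## Retrosynthetic reasoning

**29 from 28.** All hydroxyls are unmasked last, from fifteen methyl ethers and one free phenol. Methyl is chosen because the three methyl ethers of ring B arise naturally in the ring-forming sequence and because aryl methyl ethers survive organolithium, 110 °C, peracid, hydrogenolysis and palladium. The forward reaction has to cleave O–CH3 bonds and leave aryl–O–aryl bonds alone.

**28 from 24 and 25 (through 26 and 27).** The E–F ether is cut on the ring F side. Ring F enters as fluoroaldehyde 25, whose formyl group first activates displacement of the para fluoride and is then converted into the C4 hydroxyl by a peracid. The cut is made here because the hindered ring E hydroxyl of 24 is a good nucleophile, and the fluoride of 25 has no ortho substituent.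

**24 from 23, and 23 from 21 and 22.** The central C–D ether is cut because it divides the molecule into two halves that both descend from one compound, phenol 15. The D–E half is 15 activated as its triflate 22; the A–B–C half is 15 after attachment of ring A and debenzylation (21). The forward reaction must join a di-ortho-methoxy phenol to an ortho-aryloxy aryl sulfonate, which is a task for palladium catalysis and the hardest ether of the route.

**21 from 20, 19, 17, and these from 15 and 16.** The A–B ether is cut on the ring A side. Ring A enters as fluoroaldehyde 16, attacked by the single free hydroxyl of 15. The formyl group becomes the ring A C4 oxygen (peracid, then methylation), so that after hydrogenolysis the ring C hydroxyl of 21 is the only free one.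

**15 from 12 (through 13 and 14), the key disconnection.** The C1–C2 bond of ring B is cut, which removes the arene and leaves cyclobutenone 12. In 12 all five oxygens of ring B and the ether to ring C already exist. The gain is that no oxygen of ring B ever has to be differentiated on an aromatic ring, and the only hydroxyl the forward reaction liberates is the C1 hydroxyl needed for ring A and for the triflate. The forward reaction is a thermal ring opening to a dienylketene followed by 6π closure.

**12 from 8 and 9 (through 10 and 11).** The bond between the quaternary carbon and the vinyl carbon is cut, giving mixed squarate 8 and lithiated 9. The forward addition must choose between the two carbonyls of 8: it has to take the one in vinylogous conjugation with the aryloxy group, and the alkoxide must be methylated before it can rearrange.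

**8 from 4 and 6 (through 7), and 6 from 5.** The B–C ether oxygen is installed as a vinylogous ester, not by arylation. A dialkyl squarate is not a workable precursor, because exchanging an alkoxide for the better-leaving aryloxide is uphill. The dichloride 6 is therefore used: one chloride is replaced by methoxide to give 7, and the second, still an excellent leaving group, by the phenoxide of 4.

**4 from 2 and 1.** Ring C comes from 1. Its phenolic oxygen is benzylated (it later becomes the C–D ether oxygen) and its formyl group is exchanged for the hydroxyl that becomes the B–C ether oxygen.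

## Alternatives that were turned down

**Alternative 1:** The C4–O bonds of rings B, D and F are traced back to formyl groups, so the precursor is the permethylated hexamer trialdehyde A1. In the forward key step a peracid inserts oxygen between each formyl carbon and its ring by aryl migration, giving the tris(formate) A2 in one operation.
- For: the formyl groups work twice. Para to C1 of rings B, D and F they activate fluoride displacement, so the A–B, C–D and E–F ethers can be made by nucleophilic aromatic substitution, and then they become the missing hydroxyls. Aryl migration is favoured because each formyl group sits between two methoxy groups. The route is short and needs no organometallic step. On the crowded C–D ether it is stronger than the chosen route, which needs a palladium coupling there.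
- Against: the formyl group at C4 of rings B and D is meta to C6, so the B–C and D–E ethers receive no activation. They would need metal-catalysed coupling at a carbon between two oxygen substituents, or a ring B building block with a free hydroxyl next to an activated fluoride, which would condense with itself. The key step also comes last, on a hexamer with twenty-one oxygens: three oxidations must all go to completion while the very electron-rich rings A, C and E compete for the peracid.
- Comparison: Alternative 1 wins on step count. The chosen strategy offers instead the B–C and D–E ethers made as a squarate ester before the arene exists, the oxidation level of ring B fixed from the first step, and the same oxidation used only on small intermediates (steps 2, 8 and 15).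

**Alternative 2:** Ring C is cut at C2–C3 and C5–C6 into the aryloxymalonate A3 (C3–C4–C5, with the ether oxygen to ring D already on C4) and dimethyl 3-oxoglutarate A4 (C2–C1–C6). In the forward key step an alkoxide base makes both methylene carbons of A4 acylate the two ester groups of A3, and enolisation gives the trihydroxyisophthalate A5.
- For: the C–D ether is made by alkylating a phenol at an sp3 carbon, so the most congested link needs no diaryl ether coupling at all. On that bond it is clearly stronger than step 12 of the chosen route. The building blocks are cheap and the three oxygens of ring C fall into place automatically.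
- Against: under alkoxide the most acidic proton is the malonate C–H of A3. Once it is removed the two esters are poor electrophiles, and the partner A4 is itself an enolate, so two anions have to condense. A5 then needs both ester groups removed, has three undifferentiated hydroxyls of which only the one at C1 may be arylated, and requires ring B to arrive as an electrophilic pentaoxygenated arene. The ring construction is spent on the simple ring C, twice over for ring E, while the five-oxygen rings still have to be made separately.
- Comparison: the chosen strategy spends its ring construction on the pentaoxygenated ring, delivers one free hydroxyl, and obtains ring C from 1 in two steps.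

**Alternative 3:** Ring F is taken apart into the aryloxy(2-methoxyvinyl)carbene chromium complex A6 (carbene carbon and two vinyl carbons, with the E–F oxygen on the carbene carbon), ethoxyacetylene A7 and one carbonyl ligand. In the forward key step, heating inserts the alkyne and then carbon monoxide, the resulting vinylketene closes by a 6π process and tautomerises to the 4-aryloxyphenol A8.
- For: the pericyclic logic is the same as in the chosen step, a ketene closing to a phenol. Three components combine in one step, the terminal alkyne puts its ethoxy group next to the new hydroxyl, and the E–F ether is in place with C4 free. In convergence of the key step it is stronger than the chosen one.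
- Against: it builds ring F, the least demanding ring, which the chosen route obtains from 25 in two steps. Aryloxycarbene complexes are accessible only by exchange with the hindered phenol and are labile, since aryloxide leaves easily from the electrophilic carbene carbon. Ynol ethers are prone to give cyclobutenones or double-insertion products instead of the phenol, and stoichiometric chromium is needed. After A8 the two pentaoxygenated rings and the crowded A–B and C–D ethers are still unsolved.
- Comparison: the chosen strategy puts its electrocyclisation where the substitution problem actually lies.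

Key step: step 6

Assumption: the fluoroaldehydes 16 and 25 are taken as purchasable building blocks, and the stereocentre of 11 and 12 is carried as the racemate because step 6 erases it.

## Route

Step 1
Reactants: 1 syringaldehyde (4-hydroxy-3,5-dimethoxybenzaldehyde)
Product: 2 4-(benzyloxy)-3,5-dimethoxybenzaldehyde
Conditions: BnBr, K2CO3, DMF, 60 °C
Reagents that add atoms: benzyl bromide, BrCc1ccccc1
Why: Williamson ether synthesis; the phenol is acidified by the para formyl group and its potassium salt is benzylated cleanly, which masks the oxygen that later becomes the C–D ether oxygen.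

Step 2
Reactants: 2 4-(benzyloxy)-3,5-dimethoxybenzaldehyde
Product: 4 4-(benzyloxy)-3,5-dimethoxyphenol, via aryl formate 3 (not isolated)
Conditions: mCPBA, CH2Cl2, 0 °C to rt; then K2CO3 (cat.), MeOH, rt
Reagents that add atoms: 3-chloroperoxybenzoic acid (mCPBA), O=C(OO)c1cccc(Cl)c1
Why: Baeyer–Villiger (Dakin-type) oxidation; the ring with three oxygen donors migrates in preference to hydride, and the formate is removed by mild methanolysis to give the ring C phenol.

Step 3
Reactants: 5 squaric acid (3,4-dihydroxycyclobut-3-ene-1,2-dione)
Product: 6 squaryl dichloride (3,4-dichlorocyclobut-3-ene-1,2-dione)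
Conditions: (COCl)2, DMF (cat.), 1,2-dichloroethane, 50 °C
Reagents that add atoms: oxalyl chloride, O=C(Cl)C(Cl)=O
Why: Vilsmeier-type chlorodehydroxylation of a doubly vinylogous carboxylic acid, the standard preparation of this bis(vinylogous acid chloride).

Step 4
Reactants: 6 squaryl dichloride, 4 4-(benzyloxy)-3,5-dimethoxyphenol
Product: 8 3-[4-(benzyloxy)-3,5-dimethoxyphenoxy]-4-methoxycyclobut-3-ene-1,2-dione, via ester chloride 7 (not isolated)
Conditions: MeOH (1.0 equiv), Et2O, 0 °C to rt, then evaporation; 4, i-Pr2NEt, CH2Cl2, −40 to 0 °C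
Reagents that add atoms: methanol, CO
Why: Two successive addition–elimination steps on a vinylogous acid chloride; the first methoxy group deactivates the remaining chloride enough to stop at 7, and the phenoxide then enters only at the chlorinated carbon because chloride is a far better leaving group than methoxide, which sidesteps the unfavourable exchange of an alkoxide for an aryloxide on a dialkyl squarate.

Step 5
Reactants: 9 methyl vinyl ether, 8 3-[4-(benzyloxy)-3,5-dimethoxyphenoxy]-4-methoxycyclobut-3-ene-1,2-dione
Product: 12 2-[4-(benzyloxy)-3,5-dimethoxyphenoxy]-3,4-dimethoxy-4-(1-methoxyvinyl)cyclobut-2-en-1-one (racemic), via 1-methoxyvinyllithium 10 (not isolated), via lithium alkoxide adduct 11 (not isolated)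
Conditions: 9 (excess), t-BuLi, THF, −78 to 0 °C; then added to 8, THF, −78 °C; then MeOTf, −78 to 0 °C
Reagents that add atoms: methyl trifluoromethanesulfonate, COS(=O)(=O)C(F)(F)F
Why: 1,2-Addition of an α-lithiated enol ether to a squarate ester followed by in situ O-methylation; the organolithium should attack the carbonyl that is in vinylogous conjugation with the aryloxy group (the weaker donor, hence the more electrophilic carbonyl, next to the methoxy-bearing carbon), and immediate methylation of 11 prevents the acid-induced rearrangement of the free carbinol and caps the oxygen that becomes C4–OMe of ring B; the new quaternary centre forms as a racemate and is of no consequence.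

Step 6
Reactants: 12 2-[4-(benzyloxy)-3,5-dimethoxyphenoxy]-3,4-dimethoxy-4-(1-methoxyvinyl)cyclobut-2-en-1-one
Product: 15 2-[4-(benzyloxy)-3,5-dimethoxyphenoxy]-3,4,5-trimethoxyphenol, via dienylketene 13 (not isolated), via cyclohexa-2,4-dienone 14 (not isolated)
Conditions: toluene (degassed, 0.02 M), 110 °C, Ar
Reagents that add atoms: none
Why: This is a Moore-type ring expansion of a 4-alkenyl-4-alkoxycyclobutenone, the established way from squarate adducts to mono-protected hydroquinones. Heating opens the four-membered ring by conrotatory 4π cleavage of the C1–C4 bond, and the donor methoxy group on C4 rotates outward, as oxygen substituents at this position do, so the methoxyvinyl group turns inward and the (3Z)-dienylketene 13 results. The ketene carbon (future C1 of ring B) and the vinyl CH2 (future C2) are then in reach, and a thermal disrotatory 6π electrocyclisation closes the six-membered carbocycle as dienone 14. Tautomerisation of the C2 hydrogen to oxygen aromatises ring B irreversibly to phenol 15. No stereocentre is created, and the racemic quaternary centre of 12 becomes the planar C4. The selectivity required is torquoselectivity and a closure that outruns trapping of the ketene: the first is secured by the C4 methoxy donor, the second by dilute, degassed, aprotic conditions. Regiochemistry needs no control here because it was fixed by the position of the aryloxy group in 12, and the methyl group on the C4 oxygen ensures that the C1 hydroxyl is the only free one.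

Step 7
Reactants: 15 2-[4-(benzyloxy)-3,5-dimethoxyphenoxy]-3,4,5-trimethoxyphenol, 16 4-fluoro-3,5-dimethoxybenzaldehyde
Product: 17 4-{2-[4-(benzyloxy)-3,5-dimethoxyphenoxy]-3,4,5-trimethoxyphenoxy}-3,5-dimethoxybenzaldehyde
Conditions: Cs2CO3, DMSO, 110 °C
Reagents that add atoms: none
Why: Nucleophilic aromatic substitution; the para formyl group stabilises the Meisenheimer intermediate, fluoride is the best leaving group for this mechanism, and the two flanking methoxy groups are small and inductively withdrawing, so the caesium phenoxide of 15 should displace fluoride without a metal catalyst.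

Step 8
Reactants: 17 4-{2-[4-(benzyloxy)-3,5-dimethoxyphenoxy]-3,4,5-trimethoxyphenoxy}-3,5-dimethoxybenzaldehyde
Product: 19 4-{2-[4-(benzyloxy)-3,5-dimethoxyphenoxy]-3,4,5-trimethoxyphenoxy}-3,5-dimethoxyphenol, via aryl formate 18 (not isolated)
Conditions: mCPBA, CH2Cl2, 0 °C; then K2CO3 (cat.), MeOH, rt
Reagents that add atoms: 3-chloroperoxybenzoic acid (mCPBA), O=C(OO)c1cccc(Cl)c1
Why: Baeyer–Villiger (Dakin-type) oxidation as in step 2; the para aryloxy and two meta methoxy groups favour aryl migration, so the formyl group is exchanged for the C4 oxygen of ring A.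

Step 9
Reactants: 19 4-{2-[4-(benzyloxy)-3,5-dimethoxyphenoxy]-3,4,5-trimethoxyphenoxy}-3,5-dimethoxyphenol
Product: 20 2-[4-(benzyloxy)-3,5-dimethoxyphenoxy]-3,4,5-trimethoxy-1-(2,4,6-trimethoxyphenoxy)benzene (A–B–C unit, ring C benzyl ether)
Conditions: MeI, K2CO3, acetone, reflux
Reagents that add atoms: iodomethane, CI
Why: Williamson methylation of an unhindered phenol; it completes ring A as the 2,4,6-trimethoxyphenyl group so that the next step exposes a single hydroxyl.

Step 10
Reactants: 20 A–B–C unit, ring C benzyl ether
Product: 21 2,6-dimethoxy-4-[2,3,4-trimethoxy-6-(2,4,6-trimethoxyphenoxy)phenoxy]phenol (A–B–C phenol)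
Conditions: H2 (1 atm), Pd/C, EtOAc–MeOH, rt
Reagents that add atoms: none
Why: Hydrogenolysis of the benzylic C–O bond on palladium; aryl methyl ethers and diaryl ethers are inert, so only the ring C hydroxyl at C4 is set free.

Step 11
Reactants: 15 2-[4-(benzyloxy)-3,5-dimethoxyphenoxy]-3,4,5-trimethoxyphenol
Product: 22 2-[4-(benzyloxy)-3,5-dimethoxyphenoxy]-3,4,5-trimethoxyphenyl trifluoromethanesulfonate (D–E unit)
Conditions: Tf2O, pyridine, CH2Cl2, 0 °C
Reagents that add atoms: trifluoromethanesulfonic anhydride, O=S(=O)(OS(=O)(=O)C(F)(F)F)C(F)(F)F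
Why: O-Sulfonylation of a phenol; a second portion of 15 is thereby turned into the electrophile for ring D C1, because rings D and E have the same substitution as rings B and C.

Step 12
Reactants: 21 A–B–C phenol, 22 D–E triflate
Product: 23 2-{4-[2-(4-benzyloxy-3,5-dimethoxyphenoxy)-3,4,5-trimethoxyphenoxy]-3,5-dimethoxyphenoxy}-3,4,5-trimethoxy-1-(2,4,6-trimethoxyphenoxy)benzene (A–B–C–D–E unit, ring E benzyl ether)
Conditions: Pd(OAc)2 (cat.), 2-(di-tert-butylphosphino)-2′,4′,6′-triisopropylbiphenyl (cat.), K3PO4, toluene, 100 °C
Reagents that add atoms: none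
Why: Palladium-catalysed C–O cross-coupling of an aryl triflate with a phenol (Buchwald–Hartwig etherification); zerovalent palladium inserts into the aryl–OTf bond, phosphate delivers the phenoxide of 21 to the divalent arylpalladium species, and the bulky di-tert-butylbiarylphosphine together with the two ortho methoxy groups of the phenoxide drives the C–O reductive elimination that forms the C–D ether.

Step 13
Reactants: 23 A–B–C–D–E unit, ring E benzyl ether
Product: 24 pentamer phenol A–B–C–D–E (23 with the ring E benzyl ether replaced by a free C4 hydroxyl)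
Conditions: H2 (1 atm), Pd/C, EtOAc–MeOH, rt
Reagents that add atoms: none
Why: Hydrogenolysis of the last benzyl ether as in step 10; all other C–O bonds are aryl–O bonds and remain.

Step 14
Reactants: 24 pentamer phenol A–B–C–D–E, 25 4-fluoro-2,6-dimethoxybenzaldehyde
Product: 26 hexamer aldehyde (24 with the ring E oxygen arylated by a 4-formyl-3,5-dimethoxyphenyl group)
Conditions: Cs2CO3, DMSO, 100 °C
Reagents that add atoms: none
Why: Nucleophilic aromatic substitution; the fluoride of 25 is para to the formyl group and has no ortho substituent, so even the di-ortho-methoxy phenoxide of 24 should add readily, and the two methoxy groups meta to fluorine help by induction.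

Step 15
Reactants: 26 hexamer aldehyde
Product: 28 hexamer phenol (ring F 4-hydroxy-3,5-dimethoxyphenyl, all other oxygens as methyl ethers), via aryl formate 27 (not isolated)
Conditions: mCPBA, CH2Cl2, 0 °C; then K2CO3 (cat.), MeOH, rt
Reagents that add atoms: 3-chloroperoxybenzoic acid (mCPBA), O=C(OO)c1cccc(Cl)c1
Why: Baeyer–Villiger (Dakin-type) oxidation; a formyl group between two methoxy groups and para to an aryloxy group is the most favourable case for aryl migration, and it supplies the C4 oxygen of ring F.

Step 16
Reactants: 28 hexamer phenol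
Product: 29 CNP0218077.0, 2-{2-[4-(2-{3,5-dihydroxy-4-(3,4,5-trihydroxyphenoxy)phenoxy}-3,4,5-trihydroxyphenoxy)-3,5-dihydroxyphenoxy]-3,4,5-trihydroxyphenoxy}benzene-1,3,5-triol
Conditions: BBr3 (excess), CH2Cl2, −78 °C to rt, Ar; then degassed H2O, 0 °C
Reagents that add atoms: none
Why: Lewis-acid cleavage of aryl methyl ethers; boron coordinates each methoxy oxygen and bromide removes the methyl group by SN2 attack, which has no counterpart at the sp2 carbons of the diaryl ethers, so the fifteen methyl groups are lost and the ether backbone stays; aqueous work-up hydrolyses the aryl borates.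

## Compound list

1 | syringaldehyde (4-hydroxy-3,5-dimethoxybenzaldehyde) | COc1cc(C=O)cc(OC)c1O | starting material
2 | 4-(benzyloxy)-3,5-dimethoxybenzaldehyde | COc1cc(C=O)cc(OC)c1OCc1ccccc1 | intermediate
3 | 4-(benzyloxy)-3,5-dimethoxyphenyl formate | O=COc1cc(OC)c(OCc2ccccc2)c(OC)c1 | intermediate
4 | 4-(benzyloxy)-3,5-dimethoxyphenol | Oc1cc(OC)c(OCc2ccccc2)c(OC)c1 | intermediate
5 | squaric acid (3,4-dihydroxycyclobut-3-ene-1,2-dione) | O=C1C(=O)C(O)=C1O | starting material
6 | squaryl dichloride (3,4-dichlorocyclobut-3-ene-1,2-dione) | O=C1C(=O)C(Cl)=C1Cl | intermediate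
7 | 3-chloro-4-methoxycyclobut-3-ene-1,2-dione | COC1=C(Cl)C(=O)C1=O | intermediate
8 | 3-[4-(benzyloxy)-3,5-dimethoxyphenoxy]-4-methoxycyclobut-3-ene-1,2-dione | COC1=C(Oc2cc(OC)c(OCc3ccccc3)c(OC)c2)C(=O)C1=O | intermediate
9 | methyl vinyl ether | C=COC | starting material
10 | 1-methoxyvinyllithium | [Li]C(=C)OC | intermediate
11 | lithium 3-[4-(benzyloxy)-3,5-dimethoxyphenoxy]-2-methoxy-1-(1-methoxyvinyl)-4-oxocyclobut-2-en-1-olate (racemic) | [Li]OC1(C(=C)OC)C(OC)=C(Oc2cc(OC)c(OCc3ccccc3)c(OC)c2)C1=O | intermediate
12 | 2-[4-(benzyloxy)-3,5-dimethoxyphenoxy]-3,4-dimethoxy-4-(1-methoxyvinyl)cyclobut-2-en-1-one (racemic) | C=C(OC)C1(OC)C(OC)=C(Oc2cc(OC)c(OCc3ccccc3)c(OC)c2)C1=O | intermediate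
13 | (3Z)-2-[4-(benzyloxy)-3,5-dimethoxyphenoxy]-3,4,5-trimethoxyhexa-1,3,5-trien-1-one | C=C(OC)/C(OC)=C(OC)\C(Oc1cc(OC)c(OCc2ccccc2)c(OC)c1)=C=O | intermediate
14 | 2-[4-(benzyloxy)-3,5-dimethoxyphenoxy]-3,4,5-trimethoxycyclohexa-2,4-dien-1-one | O=C1CC(OC)=C(OC)C(OC)=C1Oc1cc(OC)c(OCc2ccccc2)c(OC)c1 | intermediate
15 | 2-[4-(benzyloxy)-3,5-dimethoxyphenoxy]-3,4,5-trimethoxyphenol | COc1cc(O)c(Oc2cc(OC)c(OCc3ccccc3)c(OC)c2)c(OC)c1OC | intermediate
16 | 4-fluoro-3,5-dimethoxybenzaldehyde | COc1cc(C=O)cc(OC)c1F | starting material
17 | 4-{2-[4-(benzyloxy)-3,5-dimethoxyphenoxy]-3,4,5-trimethoxyphenoxy}-3,5-dimethoxybenzaldehyde | COc1cc(C=O)cc(OC)c1Oc1cc(OC)c(OC)c(OC)c1Oc1cc(OC)c(OCc2ccccc2)c(OC)c1 | intermediate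
18 | 4-{2-[4-(benzyloxy)-3,5-dimethoxyphenoxy]-3,4,5-trimethoxyphenoxy}-3,5-dimethoxyphenyl formate | O=COc1cc(OC)c(Oc2cc(OC)c(OC)c(OC)c2Oc2cc(OC)c(OCc3ccccc3)c(OC)c2)c(OC)c1 | intermediate
19 | 4-{2-[4-(benzyloxy)-3,5-dimethoxyphenoxy]-3,4,5-trimethoxyphenoxy}-3,5-dimethoxyphenol | Oc1cc(OC)c(Oc2cc(OC)c(OC)c(OC)c2Oc2cc(OC)c(OCc3ccccc3)c(OC)c2)c(OC)c1 | intermediate
20 | 2-[4-(benzyloxy)-3,5-dimethoxyphenoxy]-3,4,5-trimethoxy-1-(2,4,6-trimethoxyphenoxy)benzene | COc1cc(OC)c(Oc2cc(OC)c(OC)c(OC)c2Oc2cc(OC)c(OCc3ccccc3)c(OC)c2)c(OC)c1 | intermediate
21 | 2,6-dimethoxy-4-[2,3,4-trimethoxy-6-(2,4,6-trimethoxyphenoxy)phenoxy]phenol | COc1cc(OC)c(Oc2cc(OC)c(OC)c(OC)c2Oc2cc(OC)c(O)c(OC)c2)c(OC)c1 | intermediate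
22 | 2-[4-(benzyloxy)-3,5-dimethoxyphenoxy]-3,4,5-trimethoxyphenyl trifluoromethanesulfonate | COc1cc(OS(=O)(=O)C(F)(F)F)c(Oc2cc(OC)c(OCc3ccccc3)c(OC)c2)c(OC)c1OC | intermediate
23 | 2-{4-[2-(4-benzyloxy-3,5-dimethoxyphenoxy)-3,4,5-trimethoxyphenoxy]-3,5-dimethoxyphenoxy}-3,4,5-trimethoxy-1-(2,4,6-trimethoxyphenoxy)benzene | COc1cc(OC)c(Oc2cc(OC)c(OC)c(OC)c2Oc2cc(OC)c(Oc3cc(OC)c(OC)c(OC)c3Oc3cc(OC)c(OCc4ccccc4)c(OC)c3)c(OC)c2)c(OC)c1 | intermediate
24 | pentamer phenol A–B–C–D–E (23 with the ring E benzyloxy group replaced by hydroxyl) | COc1cc(OC)c(Oc2cc(OC)c(OC)c(OC)c2Oc2cc(OC)c(Oc3cc(OC)c(OC)c(OC)c3Oc3cc(OC)c(O)c(OC)c3)c(OC)c2)c(OC)c1 | intermediate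
25 | 4-fluoro-2,6-dimethoxybenzaldehyde | COc1cc(F)cc(OC)c1C=O | starting material
26 | hexamer aldehyde (24 with its ring E oxygen carrying a 4-formyl-3,5-dimethoxyphenyl group as ring F) | COc1cc(OC)c(Oc2cc(OC)c(OC)c(OC)c2Oc2cc(OC)c(Oc3cc(OC)c(OC)c(OC)c3Oc3cc(OC)c(Oc4cc(OC)c(C=O)c(OC)c4)c(OC)c3)c(OC)c2)c(OC)c1 | intermediate
27 | hexamer formate (26 with the formyl group replaced by a formyloxy group) | COc1cc(OC)c(Oc2cc(OC)c(OC)c(OC)c2Oc2cc(OC)c(Oc3cc(OC)c(OC)c(OC)c3Oc3cc(OC)c(Oc4cc(OC)c(OC=O)c(OC)c4)c(OC)c3)c(OC)c2)c(OC)c1 | intermediate
28 | hexamer phenol (ring F 4-hydroxy-3,5-dimethoxyphenyl, fifteen methyl ethers) | COc1cc(OC)c(Oc2cc(OC)c(OC)c(OC)c2Oc2cc(OC)c(Oc3cc(OC)c(OC)c(OC)c3Oc3cc(OC)c(Oc4cc(OC)c(O)c(OC)c4)c(OC)c3)c(OC)c2)c(OC)c1 | intermediate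
29 | CNP0218077.0, 2-{2-[4-(2-{3,5-dihydroxy-4-(3,4,5-trihydroxyphenoxy)phenoxy}-3,4,5-trihydroxyphenoxy)-3,5-dihydroxyphenoxy]-3,4,5-trihydroxyphenoxy}benzene-1,3,5-triol | Oc1cc(O)c(Oc2cc(O)c(O)c(O)c2Oc2cc(O)c(Oc3cc(O)c(O)c(O)c3Oc3cc(O)c(Oc4cc(O)c(O)c(O)c4)c(O)c3)c(O)c2)c(O)c1 | target

## Step count and least certain steps

Total: 16 steps. Longest linear sequence: 14 steps (1, 2, 4, 5, 6, 7, 8, 9, 10, 12, 13, 14, 15, 16 from syringaldehyde 1); steps 3 and 11 are side branches.

**Step 6 (key step).** The dienylketene may be diverted before it closes: it can be captured by the phenol already formed, by traces of water or by the electron-rich ring C arene. Inward rotation of the C4 methoxy group would give the ketene geometry that cannot cyclise, and the enol ether of 12 can hydrolyse on acidic surfaces before heating. The fallback gives up the ring construction for a classical coupling and sets out from phenol 4. Copper-catalysed Ullmann coupling of 4 with 2-bromo-3,4,5-trimethoxybenzaldehyde (CuI, picolinic acid, K3PO4, DMSO, 90 °C; the ortho formyl group accelerates the substitution) would give 2-[4-(benzyloxy)-3,5-dimethoxyphenoxy]-3,4,5-trimethoxybenzaldehyde F1. Peracid oxidation would give 2-[4-(benzyloxy)-3,5-dimethoxyphenoxy]-3,4,5-trimethoxyphenyl formate F2, and methanolysis returns to the route at phenol 15.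

**Step 12.** Reductive elimination from an electron-rich arylpalladium phenoxide with three ortho substituents may be slow. Attack of the phenoxide at sulfur of the triflate (returning 15) and reduction of the triflate can then take over. The fallback abandons the union of two halves and repeats the ring expansion instead, setting out from phenol 19, which already has the substitution of a C–D–E phenol.
- 19 is esterified with 7 (made from 6 as in step 4) to give the squarate 3-(4-{2-[4-(benzyloxy)-3,5-dimethoxyphenoxy]-3,4,5-trimethoxyphenoxy}-3,5-dimethoxyphenoxy)-4-methoxycyclobut-3-ene-1,2-dione F3.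
- Addition of 10 and methylation as in step 5 would give the corresponding 2-aryloxy-3,4-dimethoxy-4-(1-methoxyvinyl)cyclobut-2-en-1-one F4.
- Heating as in step 6 would give 2-(4-{2-[4-(benzyloxy)-3,5-dimethoxyphenoxy]-3,4,5-trimethoxyphenoxy}-3,5-dimethoxyphenoxy)-3,4,5-trimethoxyphenol F5, in which the new ring is ring B.
- Substitution on 16 as in step 7 would give 4-[2-(4-{2-[4-(benzyloxy)-3,5-dimethoxyphenoxy]-3,4,5-trimethoxyphenoxy}-3,5-dimethoxyphenoxy)-3,4,5-trimethoxyphenoxy]-3,5-dimethoxybenzaldehyde F6.
- Peracid oxidation would give the corresponding aryl formate F7 and methanolysis the corresponding phenol F8; methylation with iodomethane returns to the route at 23.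

**Step 5.** The two carbonyls of 8 may not be discriminated well enough, since aryloxy and methoxy differ only moderately as donors; this would give the regioisomeric adduct. The organolithium may also displace aryloxide by conjugate addition–elimination, and incomplete O-methylation would allow rearrangement on work-up. The fallback removes the regiochemical question by using a symmetrical electrophile and sets out from 6 and 4. Two equivalents of 4 with i-Pr2NEt would give 3,4-bis[4-(benzyloxy)-3,5-dimethoxyphenoxy]cyclobut-3-ene-1,2-dione F9. Addition of 10 and methylation would give 2,3-bis[4-(benzyloxy)-3,5-dimethoxyphenoxy]-4-methoxy-4-(1-methoxyvinyl)cyclobut-2-en-1-one F10. NaOMe (cat.) in MeOH–THF at 0 °C would then exchange only the aryloxy group at C3, the β-carbon of the enone, by addition–elimination. This releases 4 and returns to the route at 12.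

**Step 7.** Substitution at a fluoride flanked by two methoxy groups by a bulky ortho-aryloxy phenoxide may be sluggish, and the aldehyde may degrade on prolonged heating in basic DMSO. The fallback reverses the polarity of the A–B bond and sets out from triflate 22. Coupling 22 with commercial 2,4,6-trimethoxyphenol under the conditions of step 12 would give 20 directly, bypassing 17 to 19. No new compound arises on this path.

**Step 16.** Cleavage of fifteen methyl ethers may stop at partially methylated products, and the free polyphenol may be lost to oxidation during isolation. The fallback changes the isolation and sets out from 28. After the BBr3 treatment the crude product is acetylated in the same flask (Ac2O, pyridine) to the hexadecaacetate of 29 F11, which can be purified on silica and separated from under-demethylated material. Deacetylation with NaOMe (cat.) in degassed MeOH, followed by acidic resin, returns to the route at 29.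

## Further compounds

F1 | step 6 | 2-[4-(benzyloxy)-3,5-dimethoxyphenoxy]-3,4,5-trimethoxybenzaldehyde | COc1cc(C=O)c(Oc2cc(OC)c(OCc3ccccc3)c(OC)c2)c(OC)c1OC
F2 | step 6 | 2-[4-(benzyloxy)-3,5-dimethoxyphenoxy]-3,4,5-trimethoxyphenyl formate | COc1cc(OC=O)c(Oc2cc(OC)c(OCc3ccccc3)c(OC)c2)c(OC)c1OC
F3 | step 12 | 3-(4-{2-[4-(benzyloxy)-3,5-dimethoxyphenoxy]-3,4,5-trimethoxyphenoxy}-3,5-dimethoxyphenoxy)-4-methoxycyclobut-3-ene-1,2-dione | COC1=C(Oc2cc(OC)c(Oc3cc(OC)c(OC)c(OC)c3Oc3cc(OC)c(OCc4ccccc4)c(OC)c3)c(OC)c2)C(=O)C1=O
F4 | step 12 | 2-(4-{2-[4-(benzyloxy)-3,5-dimethoxyphenoxy]-3,4,5-trimethoxyphenoxy}-3,5-dimethoxyphenoxy)-3,4-dimethoxy-4-(1-methoxyvinyl)cyclobut-2-en-1-one (racemic) | C=C(OC)C1(OC)C(OC)=C(Oc2cc(OC)c(Oc3cc(OC)c(OC)c(OC)c3Oc3cc(OC)c(OCc4ccccc4)c(OC)c3)c(OC)c2)C1=O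
F5 | step 12 | 2-(4-{2-[4-(benzyloxy)-3,5-dimethoxyphenoxy]-3,4,5-trimethoxyphenoxy}-3,5-dimethoxyphenoxy)-3,4,5-trimethoxyphenol | COc1cc(O)c(Oc2cc(OC)c(Oc3cc(OC)c(OC)c(OC)c3Oc3cc(OC)c(OCc4ccccc4)c(OC)c3)c(OC)c2)c(OC)c1OC
F6 | step 12 | 4-[2-(4-{2-[4-(benzyloxy)-3,5-dimethoxyphenoxy]-3,4,5-trimethoxyphenoxy}-3,5-dimethoxyphenoxy)-3,4,5-trimethoxyphenoxy]-3,5-dimethoxybenzaldehyde | COc1cc(C=O)cc(OC)c1Oc1cc(OC)c(OC)c(OC)c1Oc1cc(OC)c(Oc2cc(OC)c(OC)c(OC)c2Oc2cc(OC)c(OCc3ccccc3)c(OC)c2)c(OC)c1
F7 | step 12 | 4-[2-(4-{2-[4-(benzyloxy)-3,5-dimethoxyphenoxy]-3,4,5-trimethoxyphenoxy}-3,5-dimethoxyphenoxy)-3,4,5-trimethoxyphenoxy]-3,5-dimethoxyphenyl formate | O=COc1cc(OC)c(Oc2cc(OC)c(OC)c(OC)c2Oc2cc(OC)c(Oc3cc(OC)c(OC)c(OC)c3Oc3cc(OC)c(OCc4ccccc4)c(OC)c3)c(OC)c2)c(OC)c1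
F8 | step 12 | 4-[2-(4-{2-[4-(benzyloxy)-3,5-dimethoxyphenoxy]-3,4,5-trimethoxyphenoxy}-3,5-dimethoxyphenoxy)-3,4,5-trimethoxyphenoxy]-3,5-dimethoxyphenol | Oc1cc(OC)c(Oc2cc(OC)c(OC)c(OC)c2Oc2cc(OC)c(Oc3cc(OC)c(OC)c(OC)c3Oc3cc(OC)c(OCc4ccccc4)c(OC)c3)c(OC)c2)c(OC)c1
F9 | step 5 | 3,4-bis[4-(benzyloxy)-3,5-dimethoxyphenoxy]cyclobut-3-ene-1,2-dione | O=C1C(=O)C(Oc2cc(OC)c(OCc3ccccc3)c(OC)c2)=C1Oc1cc(OC)c(OCc2ccccc2)c(OC)c1
F10 | step 5 | 2,3-bis[4-(benzyloxy)-3,5-dimethoxyphenoxy]-4-methoxy-4-(1-methoxyvinyl)cyclobut-2-en-1-one (racemic) | C=C(OC)C1(OC)C(Oc2cc(OC)c(OCc3ccccc3)c(OC)c2)=C(Oc2cc(OC)c(OCc3ccccc3)c(OC)c2)C1=O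
F0 | step 7 | none | none
F11 | step 16 | hexadecaacetate of 29 (all sixteen hydroxyls as acetates) | CC(=O)Oc1cc(OC(C)=O)c(Oc2cc(OC(C)=O)c(OC(C)=O)c(OC(C)=O)c2Oc2cc(OC(C)=O)c(Oc3cc(OC(C)=O)c(OC(C)=O)c(OC(C)=O)c3Oc3cc(OC(C)=O)c(Oc4cc(OC(C)=O)c(OC(C)=O)c(OC(C)=O)c4)c(OC(C)=O)c3)c(OC(C)=O)c2)c(OC(C)=O)c1
A1 | alternative 1 | permethylated hexamer with formyl groups at C4 of rings B, D and F (trialdehyde) | COc1cc(OC)c(Oc2cc(OC)c(C=O)c(OC)c2Oc2cc(OC)c(Oc3cc(OC)c(C=O)c(OC)c3Oc3cc(OC)c(Oc4cc(OC)c(C=O)c(OC)c4)c(OC)c3)c(OC)c2)c(OC)c1
A2 | alternative 1 | permethylated hexamer tris(formate) at C4 of rings B, D and F | COc1cc(OC)c(Oc2cc(OC)c(OC=O)c(OC)c2Oc2cc(OC)c(Oc3cc(OC)c(OC=O)c(OC)c3Oc3cc(OC)c(Oc4cc(OC)c(OC=O)c(OC)c4)c(OC)c3)c(OC)c2)c(OC)c1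
A3 | alternative 2 | dimethyl 2-[2-(benzyloxy)-3,4,5-trimethoxyphenoxy]malonate | COC(=O)C(Oc1cc(OC)c(OC)c(OC)c1OCc1ccccc1)C(=O)OC
A4 | alternative 2 | dimethyl 3-oxoglutarate | COC(=O)CC(=O)CC(=O)OC
A5 | alternative 2 | dimethyl 5-[2-(benzyloxy)-3,4,5-trimethoxyphenoxy]-2,4,6-trihydroxyisophthalate | COC(=O)c1c(O)c(C(=O)OC)c(O)c(Oc2cc(OC)c(OC)c(OC)c2OCc2ccccc2)c1O
A6 | alternative 3 | pentacarbonyl{[4-(benzyloxy)-2,6-dimethoxyphenoxy][(E)-2-methoxyethenyl]methylidene}chromium | CO/C=C/C(Oc1c(OC)cc(OCc2ccccc2)cc1OC)=[Cr](=C=O)(=C=O)(=C=O)(=C=O)=C=O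
A7 | alternative 3 | ethoxyacetylene | CCOC#C
A8 | alternative 3 | 4-[4-(benzyloxy)-2,6-dimethoxyphenoxy]-2-ethoxy-6-methoxyphenol | CCOc1cc(Oc2c(OC)cc(OCc3ccccc3)cc2OC)cc(OC)c1O
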